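Ring B (C1, C5–C10) is divided into the C6–C5–C1 unit that ring A already holds and the chain C7–C8(C14)–C9–C10, which is isoprene. The C8=C9 alkene is the one generated by a [3,3] shift of a 1,2-dialkenylcyclopropane. In one operation a chromium alkoxycarbene hands C6 to the methyl-bearing alkene of isoprene, and the cis-divinylcyclopropane then undergoes a Cope shift. This makes C6–C7 and C1–C10, closes ring B, sets quaternary C1 and leaves C6 as an enol ether. The precursor is a pentacarbonyl[methoxy(cyclopentenyl)carbene]chromium whose fully substituted cyclopentene carries the C4 silyl ether and isopropyl group of (S)-terpinen-4-ol.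

Key step: step 7

Numbering: daucane numbers are used for all compounds, monocyclic ones included.
- C1 is the quaternary fusion carbon (methyl C15), C4 the carbinol carbon (isopropyl), C5 the fusion CH, C6 the ester carbon, and C8 carries methyl C14.
- Ring A is C1–C5; ring B is C1 plus C5–C10.
- β is the face of C15; α is the face of H5.

Assumption: the purchased (S)-terpinen-4-ol is taken as enantiomerically pure (to be checked by chiral GC), because C4 is the only source of absolute configuration.

Step 1
Reactants: 1 (S)-terpinen-4-ol
Product: 2 triethyl{[(1S)-4-methyl-1-(propan-2-yl)cyclohex-3-en-1-yl]oxy}silane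
Conditions: Et3SiOTf, 2,6-lutidine, CH2Cl2, 0 °C → rt
Reagents that add atoms: triethylsilyl triflate, CC[Si](CC)(CC)OS(=O)(=O)C(F)(F)F
Why: Silyl triflate silylation of a hindered tertiary alcohol is reliable, leaves C4 untouched, and is placed first so that the later γ-hydroxy ketone cannot close to a hemiketal and the aldol of step 3 has only one free hydroxyl to lose.

Step 2
Reactants: 2 terpinen-4-ol triethylsilyl ether
Product: 4 (3S)-6-oxo-3-(propan-2-yl)-3-(triethylsilyloxy)heptanal, via secondary ozonide 3 (not isolated)
Conditions: O3, CH2Cl2, −78 °C; Me2S, −78 °C → rt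
Reagents that add atoms: ozone, [O-][O+]=O
Why: Ozonolysis with reductive work-up cleaves the only alkene to the C1 methyl ketone and the C6 aldehyde under neutral conditions that touch neither the silyl ether nor C4.

Step 3
Reactants: 4 keto aldehyde
Product: 6 (5R)-2-methyl-5-(propan-2-yl)-5-(triethylsilyloxy)cyclopent-1-ene-1-carbaldehyde, via aldol adduct 5 (not isolated)
Conditions: dibenzylammonium trifluoroacetate (20 mol %), toluene, 45 °C
Reagents that add atoms: none
Why: In this amine-salt-catalysed intramolecular aldol condensation (5-enolexo closure of C5–C1, the ring contraction familiar from limonene-derived keto aldehydes) the aldehyde forms its enamine faster than the ketone, so C5 attacks the C1 ketone, and aldol 5 then loses its free C1 hydroxyl rather than the hindered, weakly basic C4 silyl ether in the mildly acidic medium.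

Step 4
Reactants: 6 cyclopentenecarbaldehyde
Product: 7 (5R)-2-methyl-5-(propan-2-yl)-5-(triethylsilyloxy)cyclopent-1-ene-1-carboxylic acid
Conditions: NaClO2, NaH2PO4, 2-methylbut-2-ene, t-BuOH/H2O, 0 °C → rt
Reagents that add atoms: sodium chlorite, [Na+].[O-]Cl=O
Why: The Pinnick oxidation converts α,β-unsaturated aldehydes into acids without touching the alkene, and its phosphate buffer is mild enough for a tertiary triethylsilyl ether.

Step 5
Reactants: 7 cyclopentenecarboxylic acid
Product: 8 (5R)-2-methyl-5-(propan-2-yl)-5-(triethylsilyloxy)cyclopent-1-ene-1-carbonyl chloride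
Conditions: 1-chloro-N,N,2-trimethylprop-1-en-1-amine, CH2Cl2, 0 °C → rt; volatiles removed at 0.1 mbar, used crude
Reagents that add atoms: 1-chloro-N,N,2-trimethylprop-1-en-1-amine (Ghosez reagent), CC(C)=C(Cl)N(C)C
Why: The Ghosez chloroenamine makes acid chlorides under neutral conditions, so no HCl can cleave or ionise the allylic tertiary silyl ether, and its amide by-product is volatile enough to be pumped off before the chromate step.

Step 6
Reactants: 8 acid chloride; 9 chromium hexacarbonyl, Cr(CO)6
Product: 12 pentacarbonyl{methoxy[(5R)-2-methyl-5-(propan-2-yl)-5-(triethylsilyloxy)cyclopent-1-en-1-yl]methylidene}chromium, via disodium pentacarbonylchromate 10 (not isolated), via sodium acylchromate 11 (not isolated)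
Conditions: 9, NaC10H8 (2 equiv), THF, −78 °C; 8, −78 → 0 °C; solvent change to CH2Cl2; MeOTf, 0 °C
Reagents that add atoms: methyl triflate, COS(=O)(=O)C(F)(F)F
Why: Acylation of the pentacarbonylchromate dianion by an acid chloride followed by O-methylation of the acylate is the established acid chloride entry to Fischer alkoxycarbene complexes, conjugate attack being blocked because C1 is fully substituted and C4 remaining a spectator.

Step 7
Reactants: 12 carbene complex; 13 isoprene
Product: 15 (1R,4R)-6-methoxy-4-(triethylsilyloxy)dauca-5,8-diene, via cis-divinylcyclopropane 14 (not isolated)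
Conditions: 13 (20 equiv), 2,6-di-tert-butyl-4-methylphenol (trace), toluene, sealed tube under Ar, 100 °C, then 140 °C; air, filtration through basic Al2O3
Reagents that add atoms: none
Why: Thermal loss of one CO opens a site on chromium for isoprene, the electrophilic carbene carbon C6 adds to C7, the chromacyclobutane closes onto C8 and reductive elimination gives cyclopropane 14 (bonds C6–C7 and C6–C8). The closest known chemistry is this very reaction type, the cyclopropanation of 1,3-dienes by alkenyl Fischer carbene complexes followed by divinylcyclopropane (Cope) rearrangement, a formal (4+3) cycloaddition. Ring B closes in the [3,3] shift of 14 through a boat transition state in which C6–C8 breaks and C1–C10 forms with release of cyclopropane strain, and stereoisomers of 14 with the alkenyl groups trans are fed in during the hotter stage by reversible homolysis of the C6–C8 bond, which the methoxy and vinyl groups weaken. C1, the only new stereocentre that persists, is controlled by C4: in the boat that brings C10 to the α face the C6 methoxy group lies beside the C4 oxygen atom, whereas in the other boat it is pressed against the isopropyl group, and the silyl group adds cover to the β face, so C15 should end up β. The step needs site selectivity for C7=C8 over C9=C10, which the C14 methyl group provides by making that alkene the more nucleophilic one and by stabilising the charge that builds up at tertiary, allylic C8. It also needs cyclopropanation to win over the Diels–Alder reaction typical of alkenyl carbene complexes, which is secured because both C1 and C5 are fully substituted.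

Step 8
Reactants: 15 methoxy diene
Product: 16 (1R,4R,5R)-4-(triethylsilyloxy)dauc-8-en-6-one (4β-silyloxy, 5α-H, trans-fused)
Conditions: oxalic acid, THF/H2O, 0 °C
Reagents that add atoms: water, O
Why: Mild acid hydrolysis of a 1-methoxy-1,4-diene, as practised on Birch reduction products, releases the β,γ-unsaturated ketone without moving C8=C9, and C5 should be protonated irreversibly on the α face (away from C15 and the silyl ether, with relief of the clash between the C6 methoxy and the isopropyl group) to give the trans fusion, while no equilibration is attempted because base or strong acid would conjugate the alkene through the acidic C7 hydrogens or expel the C4 oxygen.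

Step 9
Reactants: 16 silyloxy ketone
Product: 17 (1R,4R,5R)-4-hydroxydauc-8-en-6-one
Conditions: HF·pyridine, pyridine, THF, 0 °C
Reagents that add atoms: none
Why: Fluoride-mediated desilylation with buffered HF·pyridine removes the triethylsilyl group in a medium in which the β-hydroxy ketone should suffer neither retro-aldol cleavage nor dehydration nor alkene migration, all of which basic Bu4NF would invite.

Step 10
Reactants: 17 hydroxy ketone
Product: 18 (1R,4R,5S,6S)-dauc-8-ene-4,6-diol (4β,6α-diol, jaeschkeanadiol)
Conditions: Me4NBH(OAc)3, MeCN/AcOH, −30 → 0 °C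
Reagents that add atoms: none
Why: In the Evans–Saksena reduction the 4β-hydroxyl replaces an acetate on boron and delivers hydride within the complex to the β face of C6, which sets the 6α-alcohol (6S), and the reagent reduces neither unassisted ketones nor the alkene.

Step 11
Reactants: 18 diol; 19 3,4-dimethoxybenzoyl chloride (veratroyl chloride)
Product: 20 (1R,4R,5S,6S)-4-hydroxydauc-8-en-6-yl 3,4-dimethoxybenzoate (target)
Conditions: 19, Et3N, 4-dimethylaminopyridine, CH2Cl2, rt → 40 °C
Reagents that add atoms: none
Why: Acylation under nucleophilic catalysis by 4-dimethylaminopyridine esterifies the secondary 6α-hydroxyl, while the tertiary 4β-hydroxyl next to the isopropyl group is far too hindered to react.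

Compound list
1 | (S)-terpinen-4-ol | CC1=CC[C@](O)(C(C)C)CC1 | starting material
2 | triethyl{[(1S)-4-methyl-1-(propan-2-yl)cyclohex-3-en-1-yl]oxy}silane | CC1=CC[C@](O[Si](CC)(CC)CC)(C(C)C)CC1 | intermediate
3 | secondary ozonide of 2 (7,8,9-trioxabicyclo[4.2.1]nonane, bridgeheads as a mixture) | CC12CC[C@@](O[Si](CC)(CC)CC)(C(C)C)CC(OO1)O2 | intermediate
4 | (3S)-6-oxo-3-(propan-2-yl)-3-(triethylsilyloxy)heptanal | O=CC[C@](O[Si](CC)(CC)CC)(C(C)C)CCC(C)=O | intermediate
5 | 2-hydroxy-2-methyl-5-(propan-2-yl)-5-(triethylsilyloxy)cyclopentane-1-carbaldehyde (C4 fixed, C1 and C5 as mixtures) | O=CC1C(C)(O)CC[C@@]1(O[Si](CC)(CC)CC)C(C)C | intermediate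
6 | (5R)-2-methyl-5-(propan-2-yl)-5-(triethylsilyloxy)cyclopent-1-ene-1-carbaldehyde | O=CC1=C(C)CC[C@@]1(O[Si](CC)(CC)CC)C(C)C | intermediate
7 | (5R)-2-methyl-5-(propan-2-yl)-5-(triethylsilyloxy)cyclopent-1-ene-1-carboxylic acid | OC(=O)C1=C(C)CC[C@@]1(O[Si](CC)(CC)CC)C(C)C | intermediate
8 | (5R)-2-methyl-5-(propan-2-yl)-5-(triethylsilyloxy)cyclopent-1-ene-1-carbonyl chloride | ClC(=O)C1=C(C)CC[C@@]1(O[Si](CC)(CC)CC)C(C)C | intermediate
9 | chromium hexacarbonyl, Cr(CO)6 | O=C=[Cr](=C=O)(=C=O)(=C=O)(=C=O)=C=O | starting material
10 | disodium pentacarbonylchromate, Na2Cr(CO)5 | [Na+].[Na+].O=C=[Cr-2](=C=O)(=C=O)(=C=O)=C=O | intermediate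
11 | sodium pentacarbonyl(acyl)chromate of 8 | [Na+].[O-]C(C1=C(C)CC[C@@]1(O[Si](CC)(CC)CC)C(C)C)=[Cr](=C=O)(=C=O)(=C=O)(=C=O)=C=O | intermediate
12 | pentacarbonyl{methoxy[(5R)-2-methyl-5-(propan-2-yl)-5-(triethylsilyloxy)cyclopent-1-en-1-yl]methylidene}chromium | COC(C1=C(C)CC[C@@]1(O[Si](CC)(CC)CC)C(C)C)=[Cr](=C=O)(=C=O)(=C=O)(=C=O)=C=O | intermediate
13 | isoprene | C=CC(C)=C | starting material
14 | (6S,8R)-cis-divinylcyclopropane: 1-methoxy-1-cyclopentenyl-2-methyl-2-vinylcyclopropane, cyclopentenyl and vinyl on the same face | CO[C@@]1(C2=C(C)CC[C@@]2(O[Si](CC)(CC)CC)C(C)C)C[C@]1(C)C=C | intermediate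
15 | (1R,4R)-6-methoxy-4-(triethylsilyloxy)dauca-5,8-diene | COC1=C2[C@](O[Si](CC)(CC)CC)(C(C)C)CC[C@]2(C)CC=C(C)C1 | intermediate
16 | (1R,4R,5R)-4-(triethylsilyloxy)dauc-8-en-6-one | O=C1CC(C)=CC[C@@]2(C)CC[C@@](O[Si](CC)(CC)CC)(C(C)C)[C@H]12 | intermediate
17 | (1R,4R,5R)-4-hydroxydauc-8-en-6-one | O=C1CC(C)=CC[C@@]2(C)CC[C@@](O)(C(C)C)[C@H]12 | intermediate
18 | (1R,4R,5S,6S)-dauc-8-ene-4,6-diol | O[C@H]1CC(C)=CC[C@@]2(C)CC[C@@](O)(C(C)C)[C@H]12 | intermediate
19 | 3,4-dimethoxybenzoyl chloride | COc1ccc(C(=O)Cl)cc1OC | starting material
20 | (1R,4R,5S,6S)-4-hydroxydauc-8-en-6-yl 3,4-dimethoxybenzoate | COc1ccc(C(=O)O[C@H]2CC(C)=CC[C@@]3(C)CC[C@@](O)(C(C)C)[C@H]23)cc1OC | target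

Total step count: 11. Longest linear sequence: 11 steps (1 → 20).

Steps most likely to fail

1. Step 7.
- What may go wrong:
  - Carbene transfer from so crowded a complex to an unactivated diene may be slower than thermal decay of the complex.
  - Attack may fall on C9=C10 and misplace the methyl group.
  - A trans-configured cyclopropane may open by a homodienyl hydrogen shift instead of epimerising.
  - Facial selectivity at C1 may be poor.
- Fallback: it sets out from 12 and returns at 15. Isoprene is replaced by purchased 2-(trimethylsilyloxy)buta-1,3-diene. This is the electron-rich class of diene for which the cyclopropanation–Cope sequence is best established, and its oxygen substituent fixes the site of attack. The product should be the bis(enol ether) 6-methoxy-8-(trimethylsilyloxy)-4-(triethylsilyloxy)-14-nordauca-5,8-diene F1. MeLi in THF at 0 °C cleaves only the trimethylsilyl enol ether and gives the regiodefined lithium 8-enolate F2. PhNTf2 converts this into the C8 enol triflate F3. Coupling with MeMgBr under Fe(acac)3 catalysis then installs C14 on the intact C8=C9 alkene to give 15.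

2. Step 8.
- What may go wrong:
  - The C4–O bond may ionise with help from the enol ether, so that the silyloxy group is lost.
  - C5 may be protonated on the β face.
  - C8=C9 may migrate into conjugation.
- Fallback: it sets out from 15, returns at 16 and avoids acid altogether. Dimethyldioxirane (1 equiv, acetone/CH2Cl2, −78 °C) oxidises the enol ether, the most electron-rich alkene, to the 5,6-epoxy-6-methoxy compound F4. On aqueous work-up this collapses to 5-hydroxy-4-(triethylsilyloxy)dauc-8-en-6-one F5 (Rubottom-type oxidation; the configuration at C5 is of no consequence). SmI2 in THF/MeOH at −78 °C removes the α-hydroxyl (reduction of α-heterosubstituted ketones). The samarium enolate formed is protonated in situ at low temperature, with a proton source that can be varied, to give 16.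

3. Step 6.
- What may go wrong:
  - Attack of the bulky dianion on an acyl carbon flanked by C1 and quaternary C4 may be blocked.
  - Electron transfer may reduce the acid chloride instead.
- Fallback: it uses the classical Fischer synthesis, in which C5–C6 forms at an exposed CO ligand. It sets out from 9, returns at 12 and bypasses steps 1–5. Purchased 2-bromo-3-methylcyclopent-2-en-1-one reacts with i-PrMgCl/CeCl3 (THF, −78 °C) to give racemic 2-bromo-3-methyl-1-(propan-2-yl)cyclopent-2-en-1-ol F6. Preparative chromatography on a chiral phase delivers the (R)-alcohol F7. Et3SiOTf/2,6-lutidine then gives the silyl ether F8. Bromine–lithium exchange with t-BuLi (2 equiv, Et2O, −78 °C) gives the alkenyllithium F9, which cannot eliminate because that would require a five-membered cyclic allene. Addition of F9 to 9 gives the lithium acylchromate F10, and MeOTf in CH2Cl2 gives 12.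

Further compounds
F1 | step 7 | 6-methoxy-8-(trimethylsilyloxy)-4-(triethylsilyloxy)-14-nordauca-5,8-diene | COC1=C2[C@](O[Si](CC)(CC)CC)(C(C)C)CC[C@]2(C)CC=C(O[Si](C)(C)C)C1
F2 | step 7 | lithium 8-enolate of the 6-methoxy-14-nordauca-5,8-diene | [Li+].COC1=C2[C@](O[Si](CC)(CC)CC)(C(C)C)CC[C@]2(C)CC=C([O-])C1
F3 | step 7 | C8 enol triflate of the 6-methoxy-14-nordauca-5,8-diene | COC1=C2[C@](O[Si](CC)(CC)CC)(C(C)C)CC[C@]2(C)CC=C(OS(=O)(=O)C(F)(F)F)C1
F4 | step 8 | 5,6-epoxy-6-methoxy-4-(triethylsilyloxy)dauc-8-ene | COC12CC(C)=CC[C@@]3(C)CC[C@@](O[Si](CC)(CC)CC)(C(C)C)C13O2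
F5 | step 8 | 5-hydroxy-4-(triethylsilyloxy)dauc-8-en-6-one | O=C1CC(C)=CC[C@@]2(C)CC[C@@](O[Si](CC)(CC)CC)(C(C)C)C12O
F6 | step 6 | racemic 2-bromo-3-methyl-1-(propan-2-yl)cyclopent-2-en-1-ol | CC1=C(Br)C(O)(C(C)C)CC1
F7 | step 6 | (1R)-2-bromo-3-methyl-1-(propan-2-yl)cyclopent-2-en-1-ol | BrC1=C(C)CC[C@@]1(O)C(C)C
F8 | step 6 | {[(1R)-2-bromo-3-methyl-1-(propan-2-yl)cyclopent-2-en-1-yl]oxy}triethylsilane | BrC1=C(C)CC[C@@]1(O[Si](CC)(CC)CC)C(C)C
F9 | step 6 | [(5R)-2-methyl-5-(propan-2-yl)-5-(triethylsilyloxy)cyclopent-1-en-1-yl]lithium | [Li]C1=C(C)CC[C@@]1(O[Si](CC)(CC)CC)C(C)C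
F10 | step 6 | lithium pentacarbonyl(acyl)chromate | [Li+].[O-]C(C1=C(C)CC[C@@]1(O[Si](CC)(CC)CC)C(C)C)=[Cr](=C=O)(=C=O)(=C=O)(=C=O)=C=O
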